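At early times the north-west run, 0.80 M of starting material at 0 °C, gave 22% of single ring after 1.00 h, yet its last reading, at 12.0 h, stood at 61%. So I had to decide what to charge next, and whether to leave the flask warm after 20 h.

| flask | starting material | temperature | remark | time |
|---|---|---|---|---|
| north-west | 0.80 M | 0 °C | run made earlier |  |
| delta | 0.40 M | 0 °C |  | 40 h |
| eta | 0.40 M | −25 °C |  | 40 h |
| gamma | 0.40 M |  | at 0 °C until 20 h, from then on at −25 °C | 40 h |

north-west run (percent of the starting material charged)

| time / h | single ring / % |
|---|---|
| 1.00 | 22 |
| 1.50 | 30 |
| 2.50 | 42 |
| 4.00 | 51 |
| 8.00 | 59 |
| 12.0 | 61 |

(each reading ± 1.5 percentage points)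

- the earlier runs do not show what temperature does; that part of a forecast is a guess

- the flask that comes out highest in amount of single ring, in percent of the starting material charged, or "all alike" when all lie within 1.5 percentage points (delta / eta / gamma / all alike)
- single ring at the end, in percent of the starting material charged, delta
- single ring at the end, in percent of the starting material charged, eta
- single ring at the end, in percent of the starting material charged, gamma

I treated the missing material as a correction to ring closure and reckoned that correction by itself. At its last reading the north-west run had 0.639 parts of material not read as single ring per part of single ring, a figure that carries the scatter of that reading. I assumed, though one run cannot show it, that the loss takes two molecules of starting material while ring closure takes one, so this ratio grows in proportion to the charge c. That gives the side ratio per unit of charge, g = 0.799 /M, an inverted selectivity factor, and a yield of 1/(1 + gc). At 0.40 M this gives 75.8%, above the north-west reading, so I would charge 0.40 M. Between 8.00 h and 12.0 h the readings rose 2 percentage points against a scatter of 1.5 points, and they stop there. They cannot say whether single ring holds afterwards, so I would cool at 20 h as a precaution. What cold does from the start, in eta, I could not reckon.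

The forecast gave 62% for delta (56% to 70%), 35% for eta (16% to 55%) and 64% for gamma (57% to 73%), and picked gamma. On dilution it parts from my reckoning, with delta lower than my figure: “I expect little concentration effect”.

The simulation gave 62.1% in delta, 19.3% in eta and 70.0% in gamma, so gamma came out highest.

    open dimer → ring dimer (k = 1.70 × 10⁻⁵ /s, Ea = 91.0 kJ/mol)
    2 starting material → open dimer (k = 5.20 × 10⁻⁵ /M/s, Ea = 68.0 kJ/mol)
    starting material + open dimer → open trimer (k = 1.40 × 10⁻⁴ /M/s, Ea = 77.0 kJ/mol)
    starting material → single ring (k = 8.10 × 10⁻⁵ /s, Ea = 87.0 kJ/mol)
    single ring ⇌ isomer of the product (K = 2.00, k = 1.90 × 10⁻⁶ /s, Ea = 100 kJ/mol, ΔH = −47.0 kJ/mol)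
    (constants at 0 °C)

My 75.8% from g stood above delta and gamma, and those two part after the change. Delta and gamma both held 70.1% at 20.0 h, but by 40.0 h delta held 16.5% of isomer of the product against 8.49% in gamma. Isomerisation is part of delta's shortfall: with that step taken away, delta ends at 78.6% instead of 62.1%. Eta, which g does not reach, still held 61.3% of starting material at 40.0 h, and the length of the run is the largest single effect on its 19.3% of single ring, which stands at 57.5% after 400 h.

For the neighbour of gamma charged with 1.0 M, g gives 55.6%; the simulation gave 52.6% of single ring, with 6.56% as isomer of the product.

The runs are simulated from invented constants; scatter was added.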